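The runs are simulated with constants of no real substance, and the scatter is random.

At 3.0 min I read a flask of racemic substrate and dosed partner, and I want to know what stands in it.

in all of them: left-handed substrate 0.10 M; right-handed substrate 0.10 M; precatalyst 7.3 mM
- alpha: partner 0.10 M (in portions, 3); run made earlier; portions every 4.0 s
- eta: partner 0.40 M (in portions, 3); run made earlier; portions every 4.0 s
- flask: partner 0.200 M (in portions, 3); the portions of partner follow each other after 4.0 s, the first at the start; time 3.0 min

- alpha (time / min: left-handed substrate / %, left-handed product / %, right-handed product / %): 0.833: 28.3, 31.1, 10.0; 2.00: 28.0, 32.2, 11.6; 2.50: 29.5, 32.3, 12.8; 4.00: 28.1, 32.9, 13.4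
- eta (time / min: left-handed substrate / %, left-handed product / %, right-handed product / %): 0.250: 6.6, 59.1, 27.2; 0.667: 0.4, 67.5, 32.0; 1.50: 0.4, 69.5, 33.4; 4.00: 0, 67.5, 32.8

(standard deviation of a reading: 1 percentage point)

- at 3.0 min, what has stopped the reaction, if anything has (it is still moving / all of the left-handed substrate has reacted / forward and back rates have come level / the partner has run out first / no working catalyst is left)
- share of the left-handed substrate and right-handed substrate together used up at 3.0 min
- left-handed product at 3.0 min, in percent of the left-handed substrate and right-handed substrate together charged
- right-handed product at 3.0 min, in percent of the left-handed substrate and right-handed substrate together charged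

- partner is single-handed; left-handed substrate and right-handed substrate are mirror images of each other, charged as a racemate, each of them at the stated concentration
- steps thought possible: partner + left-handed substrate -> left-handed product; partner + right-handed substrate -> right-handed product; left-handed substrate + racemization catalyst <-> right-handed substrate + racemization catalyst; precatalyst -> racemization catalyst; 2 racemization catalyst -> spent catalyst; partner -> decomposed reagent
- the reaction counts as stopped when no species that holds the left-handed substrate and right-handed substrate together changes by six tenths of a point or more over the second half of the time
- the handed part of partner does not stay in what it makes, so the products of the two hands are mirror images too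

In alpha at 4.00 min, left-handed substrate and left-handed product add to 61.0 %, more than the 50.0 % charged of that hand, so right-handed substrate is crossing over. I therefore reckon with both hands level, as one pool. Coupling and decomposition are each first order in partner, so time drops out of their ratio, and the portions with it. Partner charged = pool used + L·ln(pool at start/pool at end), where L is the loss constant, the decomposition constant over the mean coupling constant. Alpha at 4.00 min has used 46.3 % of its pool, so L is 0.0119 M. That is 5.95 % of the flask's pool of 0.200 M, which matches its partner charge. Two Newton rounds on the balance leave 12.4 % of the pool, a conversion of 87.6 %.

The weak link is L. It hangs on a difference of 0.00740 M, while one point of scatter on each of two readings is 0.00283 M. So I average alpha from 2.00 min on, products and left-handed substrate together, and read a conversion of 44.0 %. That gives 0.0207 M for the loss constant, the [pool] at which partner divides equally between coupling and decomposition. As a share of the flask's pool it is 10.3 %, which leaves 17.8 %, a conversion of 82.2 %. Product ratios read 2.46 in alpha at 4.00 min and 2.06 in eta at 4.00 min. Their midpoint, 2.26, splits my conversion into 56.9 % left-handed and 25.2 % right-handed product.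

The forecast says: the partner has run out first, conversion 85 % (79 % to 92 %), left-handed product 60 % (55 % to 65 %), right-handed product 25 % (21 % to 29 %). Its grounds: “Coupling and decomposition are both first order in partner”. My reforged conversion is lower.

The flask gives: the partner has run out first, with 0.014 % of its partner left; conversion 83.0 %, left-handed product 58.8 %, right-handed product 24.2 %.

    partner + left-handed substrate → left-handed product (k = 1.19 /M/s)
    partner + right-handed substrate → right-handed product (k = 0.443 /M/s)
    left-handed substrate + racemization catalyst ⇌ right-handed substrate + racemization catalyst, rate k3*[racemization catalyst]*[left-handed substrate] forward; the back reaction follows from the equilibrium constant (k = 194 /M/s)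
    precatalyst → racemization catalyst (k = 0.0196 /s)
    2 racemization catalyst → spent catalyst (k = 1.70 /M/s)
    partner → decomposed reagent (k = 0.0154 /s)

With the step from partner to decomposed reagent struck out, the flask reaches a conversion of 96.6 % instead of 83.0 %, so that step is the main reason it stops short. At the flask's conversion, the loss constant charges 0.0367 M of partner to decomposition, and the flask holds 0.0340 M of decomposed reagent at 3.00 min. For a neighbour flask with 0.050 M of partner, the same balance gives a conversion of 22.4 %. The simulation of that neighbour gives 22.6 %.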